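**Retrosynthetic overview**
1. C2–Br and C3–Cl are set last, by anti addition of Br⁺/Cl⁻ to the ring B alkene of a 10-bromochamigra-2,7(14)-dien-9-ol.
2. Ring A and the spiro centre C6 come from a bromonium-ion spirocyclisation of an (E)-γ-bisabolene that already carries C9–OH, C10–Br and C11–Cl; the bromonium ion is released from the bromochloride.
3. That chain comes from α-selective addition of an (E)-allylbarium (C8) to (R)-2-bromo-3-chloro-3-methylbutanal, itself made from prenol.
4. Ring B and its (E)-exocyclic alkene come from closure of a nerolidyl-type allyl cation onto a vinylsilane of fixed geometry (silicon replaced with retention).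
5. Order of ring formation: ring B first, ring A second.

Assumption: comments use chamigrene locants (spiro carbon C6, ring A = C6–C11, ring B = C1–C6, exocyclic CH2 = C14); in step 5 the ligand enantiomer is the one that gives (R)-10, to be confirmed once on 10.

**Step 1**
Reactants: 1 3-(trimethylsilyl)prop-2-yn-1-ol
Product: 3 (Z)-3-iodo-2-methyl-3-(trimethylsilyl)prop-2-en-1-ol, via cyclic alkenylmagnesium alkoxide 2 (not isolated)
Conditions: MeMgBr (3 equiv), CuI (10 mol%), Et2O, −10 °C to rt; then I2, THF, −78 to 0 °C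
Reagents that add atoms: methylmagnesium bromide C[Mg]Br; iodine II
Why: Copper-catalysed, alkoxide-directed anti-carbomagnesiation of a propargylic alcohol puts methyl on the carbon next to CH2O and magnesium on the silyl-bearing carbon inside a five-membered chelate, so iodinolysis with retention leaves iodine cis to CH2OH and silicon cis to the new methyl.

**Step 2**
Reactants: 3 (Z)-3-iodo-2-methyl-3-(trimethylsilyl)prop-2-en-1-ol; 4 3-methylpenta-1,4-dien-3-ol
Product: 6 (2E)-2,6-dimethyl-3-(trimethylsilyl)octa-2,7-diene-1,6-diol, via B-alkyl-9-BBN adduct 5 (not isolated)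
Conditions: 4 (3 equiv), 9-BBN (1.5 equiv), THF, 0 °C to rt; then 3, Pd(dppf)Cl2 (5 mol%), 3 M aq NaOH, THF, 50 °C
Reagents that add atoms: none
Why: B-alkyl Suzuki–Miyaura coupling: 9-BBN adds anti-Markovnikov to one of the two equivalent vinyl groups of 4 and the alkyl group is transferred to the alkenyl iodide with retention of geometry; the carbinol centre is racemic and is destroyed in step 3.

**Step 3**
Reactants: 6 (2E)-2,6-dimethyl-3-(trimethylsilyl)octa-2,7-diene-1,6-diol
Product: 7 (E)-2-(4-methylcyclohex-3-en-1-ylidene)propan-1-ol (ring CH2 next to the ring alkene is cis to the methyl)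
Conditions: Bi(OTf)3 (5 mol%), 2,6-di-tert-butyl-4-methylpyridine (10 mol%), CH2Cl2/HFIP 9:1, −40 to 0 °C
Reagents that add atoms: none
Why: Proposed new method: the Lewis acid ionises the tertiary allylic alcohol to a nerolidyl-type allyl cation whose CH2 terminus attacks the silicon-bearing alkene carbon through a six-membered transition state, and the β-silyl cation loses the silyl group after the least-motion 60° rotation, so the new ring bond takes the place of silicon with retention and the exocyclic alkene is (E); the closest known chemistry is the vinylsilane-terminated cation–olefin cyclisation (ipso substitution with retention) and the acid-mediated cyclisation of nerolidol to bisabolenes.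

**Step 4**
Reactants: 7 (E)-2-(4-methylcyclohex-3-en-1-ylidene)propan-1-ol
Product: 8 (E)-4-(1-chloropropan-2-ylidene)-1-methylcyclohex-1-ene
Conditions: NCS, Me2S, CH2Cl2, −30 to 0 °C; used at once
Reagents that add atoms: N-chlorosuccinimide ClN1C(=O)CCC1=O
Why: Corey–Kim chlorination: chloride displaces the alkoxysulfonium group at the primary allylic carbon (SN2, no allylic shift, neutral medium), so the (E)-tetrasubstituted alkene is untouched.

**Step 5**
Reactants: 9 3-methylbut-2-en-1-ol (prenol)
Product: 10 (R)-2-bromo-3-chloro-3-methylbutan-1-ol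
Conditions: NBS (1.05 equiv), ClTi(OiPr)3 (1.1 equiv), chiral tridentate Schiff-base ligand (salicylaldimine of a 1,2-amino alcohol, 20 mol%), hexanes, −20 °C
Reagents that add atoms: N-bromosuccinimide BrN1C(=O)CCC1=O; chlorotitanium triisopropoxide CC(C)O[Ti](Cl)(OC(C)C)OC(C)C
Why: Titanium-mediated catalytic enantioselective bromochlorination of an allylic alcohol: the ligand-bound titanium alkoxide delivers chloride to the tertiary carbon anti to the bromonium ion at C2, which sets the bromine-bearing centre (later C10) as (R).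

**Step 6**
Reactants: 10 (R)-2-bromo-3-chloro-3-methylbutan-1-ol
Product: 11 (R)-2-bromo-3-chloro-3-methylbutanal
Conditions: Dess–Martin periodinane, CH2Cl2, 0 °C; filtered cold and used crude
Reagents that add atoms: none
Why: Dess–Martin oxidation is neutral and cold, so the α-bromo aldehyde is formed without enolisation and the stereocentre is kept.

**Step 7**
Reactants: 8 (E)-4-(1-chloropropan-2-ylidene)-1-methylcyclohex-1-ene; 11 (R)-2-bromo-3-chloro-3-methylbutanal
Product: 13 (3R,4R,E)-3-bromo-2-chloro-2-methyl-6-(4-methylcyclohex-3-en-1-ylidene)heptan-4-ol, via allylbarium chloride 12 (not isolated)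
Conditions: BaI2, lithium biphenylide (2 equiv), THF, rt; 8, −78 °C; then 11, −78 °C; AcOH quench at −78 °C
Reagents that add atoms: none
Why: Yamamoto-type allylbarium addition: the allylbarium keeps its alkene geometry at −78 °C and adds through its α-carbon (the γ-carbon is fully substituted), and the Cornforth/polar Felkin–Anh transition state of the α-bromo aldehyde gives the anti bromohydrin, that is the (R) carbinol centre (later C9).

**Step 8**
Reactants: 13 (3R,4R,E)-3-bromo-2-chloro-2-methyl-6-(4-methylcyclohex-3-en-1-ylidene)heptan-4-ol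
Product: 14 (2S,3R,6S)-2-bromo-1,1,9-trimethyl-5-methylidenespiro[5.5]undec-8-en-3-ol
Conditions: HFIP, 2,6-di-tert-butyl-4-methylpyridine (1.2 equiv), 0 °C to rt
Reagents that add atoms: none
Why: Solvolytic bromonium-ion spirocyclisation: HFIP ionises the tertiary chloride with anchimeric help from bromine to a configurationally defined bromonium ion, the tetrasubstituted alkene opens it at C11 through a chair transition state (Br equatorial, OH axial) so that the ring CH2 cis to the methyl ends up equatorial and cis to Br (6S), and the C7 cation loses a C14 proton to the hindered base (C8–H is deactivated by the adjacent C–O) to give the exocyclic methylene.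

**Step 9**
Reactants: 14 (2S,3R,6S)-2-bromo-1,1,9-trimethyl-5-methylidenespiro[5.5]undec-8-en-3-ol
Product: 15 (2S,3R,6S,8S,9S)-2,8-dibromo-9-chloro-1,1,9-trimethyl-5-methylidenespiro[5.5]undecan-3-ol
Conditions: NBS (1.05 equiv), LiCl (3 equiv), MeCN/CH2Cl2, −40 °C
Reagents that add atoms: N-bromosuccinimide BrN1C(=O)CCC1=O; lithium chloride [Li+].[Cl-]
Why: Electrophilic anti bromochlorination: the trisubstituted ring B alkene reacts faster than the hindered 1,1-disubstituted one, the bromonium ion forms on the face away from the axial C7 and its overhanging methylene, and chloride opens it at the tertiary carbon (Markovnikov) from the other face, giving 8S,9S with both halogens equatorial.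

**Compound list**
1 | 3-(trimethylsilyl)prop-2-yn-1-ol | C[Si](C)(C)C#CCO | starting material
2 | 4-methyl-3-(trimethylsilyl)-2,5-dihydro-1,2-oxamagnesole (cyclic alkenylmagnesium alkoxide) | CC1=C([Si](C)(C)C)[Mg]OC1 | intermediate
3 | (Z)-3-iodo-2-methyl-3-(trimethylsilyl)prop-2-en-1-ol (I cis to CH2OH) | OC/C(C)=C(\I)[Si](C)(C)C | intermediate
4 | 3-methylpenta-1,4-dien-3-ol | C=CC(C)(O)C=C | starting material
5 | 5-(9-borabicyclo[3.3.1]nonan-9-yl)-3-methylpent-1-en-3-ol (racemic) | C=CC(C)(O)CCB1C2CCCC1CCC2 | intermediate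
6 | (2E)-2,6-dimethyl-3-(trimethylsilyl)octa-2,7-diene-1,6-diol (Si cis to the C2 methyl; racemic at C6) | OC/C(C)=C(\CCC(C)(O)C=C)[Si](C)(C)C | intermediate
7 | (E)-2-(4-methylcyclohex-3-en-1-ylidene)propan-1-ol | OC/C(C)=C1/CC=C(C)CC1 | intermediate
8 | (E)-4-(1-chloropropan-2-ylidene)-1-methylcyclohex-1-ene | ClC/C(C)=C1/CC=C(C)CC1 | intermediate
9 | 3-methylbut-2-en-1-ol (prenol) | CC(C)=CCO | starting material
10 | (R)-2-bromo-3-chloro-3-methylbutan-1-ol | OC[C@@H](Br)C(C)(C)Cl | intermediate
11 | (R)-2-bromo-3-chloro-3-methylbutanal | O=C[C@@H](Br)C(C)(C)Cl | intermediate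
12 | [(E)-2-(4-methylcyclohex-3-en-1-ylidene)propyl]barium chloride | C\C(C[Ba]Cl)=C1/CC=C(C)CC1 | intermediate
13 | (3R,4R,E)-3-bromo-2-chloro-2-methyl-6-(4-methylcyclohex-3-en-1-ylidene)heptan-4-ol | C\C(C[C@@H](O)[C@@H](Br)C(C)(C)Cl)=C1/CC=C(C)CC1 | intermediate
14 | (2S,3R,6S)-2-bromo-1,1,9-trimethyl-5-methylidenespiro[5.5]undec-8-en-3-ol | C=C1C[C@@H](O)[C@@H](Br)C(C)(C)[C@]12CCC(C)=CC2 | intermediate
15 | (2S,3R,6S,8S,9S)-2,8-dibromo-9-chloro-1,1,9-trimethyl-5-methylidenespiro[5.5]undecan-3-ol | C=C1C[C@@H](O)[C@@H](Br)C(C)(C)[C@]12CC[C@](C)(Cl)[C@@H](Br)C2 | target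

**Totals**
Total step count: 9. Longest linear sequence: 7 (steps 1, 2, 3, 4, 7, 8, 9).

**Steps most likely to fail, with fallbacks**

Step 3. Protodesilylation, or re-ionisation of the primary allylic alcohol, could erode the (E) geometry. The fallback sets out from 3 and comes back at 7. 4-Bromo-2-methylbut-1-ene and zinc give (3-methylbut-3-en-1-yl)zinc bromide F1, which is coupled with 3 under Pd(dppf)Cl2 catalysis to (E)-2,6-dimethyl-3-(trimethylsilyl)hepta-2,6-dien-1-ol F2. Iododesilylation with N-iodosuccinimide in MeCN/HFIP (retention) gives (E)-3-iodo-2,6-dimethylhepta-2,6-dien-1-ol F3. Suzuki coupling with allylboronic acid pinacol ester and aq NaOH gives (E)-2,6-dimethyl-3-(prop-2-en-1-yl)hepta-2,6-dien-1-ol F4. Ring-closing metathesis with second-generation Grubbs catalyst then closes the ring B alkene and gives 7 with the same geometry.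

Step 7. The α-bromo aldehyde may epimerise, eliminate or close to an epoxide under the basic barium reagent. The fallback sets out from 12 and comes back at 13. The allylbarium 12 is added at −78 °C to 3-methylbut-2-enal to give racemic (E)-2-methyl-6-(4-methylcyclohex-3-en-1-ylidene)hept-2-en-4-ol F5. Dess–Martin oxidation gives (E)-2-methyl-6-(4-methylcyclohex-3-en-1-ylidene)hept-2-en-4-one F6 ((E)-γ-atlantone). Reduction with (S)-2-methyl-CBS-oxazaborolidine and catecholborane gives (4R,E)-2-methyl-6-(4-methylcyclohex-3-en-1-ylidene)hept-2-en-4-ol F7. Hydroxyl-directed bromochlorination (NBS, ClTi(OiPr)3, the matched Schiff-base ligand) of the allylic alkene then gives 13; allylic 1,3-strain already favours the anti bromohydrin.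

Step 8. The free hydroxyl may capture the bromonium ion, a boat transition state would give the C6 epimer, and the endocyclic alkene may form in place of the methylene. The fallback sets out from 13 and comes back at 14. Trifluoroacetic anhydride and pyridine convert 13 into (3R,4R,E)-3-bromo-2-chloro-2-methyl-6-(4-methylcyclohex-3-en-1-ylidene)heptan-4-yl trifluoroacetate F8, whose ester carbonyl is too poor a donor to participate. Ionisation in HFIP with the same hindered pyridine gives (2S,3R,6S)-2-bromo-1,1,9-trimethyl-5-methylidenespiro[5.5]undec-8-en-3-yl trifluoroacetate F9. Methanolysis (K2CO3, MeOH, 0 °C) gives 14.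

**Further compounds**
F1 | step 3 | (3-methylbut-3-en-1-yl)zinc bromide | C=C(C)CC[Zn]Br
F2 | step 3 | (E)-2,6-dimethyl-3-(trimethylsilyl)hepta-2,6-dien-1-ol | OC/C(C)=C(\CCC(C)=C)[Si](C)(C)C
F3 | step 3 | (E)-3-iodo-2,6-dimethylhepta-2,6-dien-1-ol | OC/C(C)=C(\CCC(C)=C)I
F4 | step 3 | (E)-2,6-dimethyl-3-(prop-2-en-1-yl)hepta-2,6-dien-1-ol | OC/C(C)=C(\CCC(C)=C)CC=C
F5 | step 7 | (E)-2-methyl-6-(4-methylcyclohex-3-en-1-ylidene)hept-2-en-4-ol (racemic) | C\C(CC(O)C=C(C)C)=C1/CC=C(C)CC1
F6 | step 7 | (E)-2-methyl-6-(4-methylcyclohex-3-en-1-ylidene)hept-2-en-4-one | C\C(CC(=O)C=C(C)C)=C1/CC=C(C)CC1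
F7 | step 7 | (4R,E)-2-methyl-6-(4-methylcyclohex-3-en-1-ylidene)hept-2-en-4-ol | C\C(C[C@@H](O)C=C(C)C)=C1/CC=C(C)CC1
F8 | step 8 | (3R,4R,E)-3-bromo-2-chloro-2-methyl-6-(4-methylcyclohex-3-en-1-ylidene)heptan-4-yl trifluoroacetate | C\C(C[C@@H](OC(=O)C(F)(F)F)[C@@H](Br)C(C)(C)Cl)=C1/CC=C(C)CC1
F9 | step 8 | (2S,3R,6S)-2-bromo-1,1,9-trimethyl-5-methylidenespiro[5.5]undec-8-en-3-yl trifluoroacetate | C=C1C[C@@H](OC(=O)C(F)(F)F)[C@@H](Br)C(C)(C)[C@]12CCC(C)=CC2
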